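**Strategy.** The diaryl ether is not made by C–O coupling. Its oxygen joins C6 of ring A of unit 1 (the 4'-methoxyflavone), crowded by the C5 and C7 oxygens, to C4' of ring B of unit 2, a para-disubstituted benzene. Ring B is therefore grown on the oxygen: the ethynyl ether of 2,6-bis(benzyloxy)-4-(methoxymethoxy)phenol adds across C3 and C6 of methyl coumalate and expels CO2, which should give the 4-aryloxybenzoate in one operation. The ester later becomes C2 of unit 2; the MOM-masked oxygen, para to the ether, becomes O1 of unit 1.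

Key step: step 8

Remark: the terminal aryl ethynyl ether 13, shielded by its two flanking benzyloxy groups, is assumed to survive cold handling in solution and is used the same day without storage.

Step 1
Reactants: 1 3,4,5-trihydroxybenzaldehyde
Product: 2 4-(allyloxy)-3,5-dihydroxybenzaldehyde
Conditions: allyl bromide (1.05 equiv), NaHCO3, NaI (cat.), DMF, 40 °C, N2
Reagents that add atoms: allyl bromide, C=CCBr
Why: Williamson etherification under a weak base that ionises only the 4-OH, the most acidic hydroxyl because it is para to the formyl group, so the central oxygen alone should be capped.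

Step 2
Reactants: 2 4-(allyloxy)-3,5-dihydroxybenzaldehyde
Product: 3 4-(allyloxy)-3,5-bis(benzyloxy)benzaldehyde
Conditions: BnBr (2.3 equiv), K2CO3, DMF, 50 °C
Reagents that add atoms: benzyl bromide, BrCc1ccccc1
Why: exhaustive Williamson benzylation of the two remaining phenols, which places benzyl ethers on the oxygens that become O5 and O7 of unit 1 and leaves the allyl ether as an orthogonal cap.

Step 3
Reactants: 3 4-(allyloxy)-3,5-bis(benzyloxy)benzaldehyde
Product: 5 4-(allyloxy)-3,5-bis(benzyloxy)phenol, via aryl formate 4 (not isolated)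
Conditions: mCPBA, CH2Cl2, 0 °C → rt; aq. NaHCO3 wash; then K2CO3 (cat.), MeOH, rt
Reagents that add atoms: mCPBA, O=C(OO)c1cccc(Cl)c1
Why: Baeyer–Villiger (Dakin-type) oxidation, in which the electron-rich trialkoxyphenyl group migrates to oxygen and the resulting formate is methanolysed, while the electron-poor terminal alkene of the allyl ether reacts far more slowly with the peracid.

Step 4
Reactants: 5 4-(allyloxy)-3,5-bis(benzyloxy)phenol
Product: 6 2-(allyloxy)-1,3-bis(benzyloxy)-5-(methoxymethoxy)benzene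
Conditions: MOMCl, i-Pr2NEt, CH2Cl2, 0 °C → rt
Reagents that add atoms: chloromethyl methyl ether, COCCl
Why: O-alkylation of the only free phenol to its MOM acetal, a group that tolerates n-BuLi at low temperature and LiN(SiMe3)2 and is later removed by acid without loss of benzyl ethers.

Step 5
Reactants: 6 2-(allyloxy)-1,3-bis(benzyloxy)-5-(methoxymethoxy)benzene
Product: 7 2,6-bis(benzyloxy)-4-(methoxymethoxy)phenol
Conditions: Pd(PPh3)4 (cat.), morpholine, THF, rt
Reagents that add atoms: none
Why: Tsuji–Trost deallylation, in which ionisation to a π-allylpalladium complex releases the hindered phenoxide and morpholine traps the allyl group, with benzyl and MOM ethers untouched.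

Step 6
Reactants: 7 2,6-bis(benzyloxy)-4-(methoxymethoxy)phenol; 8 trichloroethylene
Product: 10 1,3-bis(benzyloxy)-2-{[(E)-1,2-dichloroethenyl]oxy}-5-(methoxymethoxy)benzene, via dichloroacetylene 9 (not isolated)
Conditions: K2CO3, DMF, 70 °C, N2 (closed system; dichloroacetylene is toxic)
Reagents that add atoms: none
Why: base-mediated dehydrochlorination of 8 and anti addition of the phenoxide to the resulting dichloroacetylene (nucleophilic vinylation), an attack on an unhindered sp carbon that the crowded oxygen can reach and that should give the E ether.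

Step 7
Reactants: 10 1,3-bis(benzyloxy)-2-{[(E)-1,2-dichloroethenyl]oxy}-5-(methoxymethoxy)benzene
Product: 13 1,3-bis(benzyloxy)-2-(ethynyloxy)-5-(methoxymethoxy)benzene, via chloroethynyl ether 11 (not isolated), via lithium aryloxyacetylide 12 (not isolated)
Conditions: n-BuLi (2.2 equiv), THF, −78 °C → −40 °C; then H2O, −78 °C; cold work-up, solution used at once
Reagents that add atoms: none
Why: dehydrochlorination to the chloroalkyne followed by chlorine–lithium exchange and protonation, the established route from 1,2-dichlorovinyl ethers to ynol ethers, run cold so that ortho-lithiation next to the MOM ether and Wittig rearrangement of the benzyl ethers should not compete.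

Step 8
Reactants: 13 1,3-bis(benzyloxy)-2-(ethynyloxy)-5-(methoxymethoxy)benzene; 14 methyl coumalate
Product: 16 methyl 4-[2,6-bis(benzyloxy)-4-(methoxymethoxy)phenoxy]benzoate, via bicyclic lactone 15 (not isolated)
Conditions: 14 (1.5 equiv), toluene, 90 °C, sealed tube, Ar
Reagents that add atoms: none
Why: Inverse-electron-demand Diels–Alder reaction: the electron-rich alkyne of 13 adds across C3 and C6 of the electron-poor 2-pyrone 14 to give the 2-oxabicyclo[2.2.2]octadienone 15, which loses CO2 by retro-[4+2] cycloreversion and aromatises. The closest known reaction type is the cycloaddition–decarboxylation of methyl coumalate with electron-rich alkynes and enol ethers, which gives para-substituted benzoates. The new benzene ring (ring B of unit 2) is closed by intermolecular [4+2] annulation, two carbons from the alkyne and four from pyrone C3–C6, forming the C3–C4 and C5–C6 bonds of the benzoate. No stereocentre remains, since the two bridgehead centres of 15 disappear with CO2. The selectivity needed is regiochemical: the unsubstituted, electron-rich alkyne carbon should bond to pyrone C6, the most electrophilic position (β to the ester, δ to the lactone carbonyl), so the oxygen-bearing carbon ends on C3 and the aryloxy group para to the ester. Unlike alkyl ynol ethers, 13 cannot fragment to a ketene and an alkene on heating because its oxygen carries an aryl group with no β-hydrogen.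

Step 9
Reactants: 17 2',4',6'-trihydroxyacetophenone
Product: 18 1-[2,4-bis(benzyloxy)-6-hydroxyphenyl]ethan-1-one
Conditions: BnBr (2.1 equiv), K2CO3, DMF, rt
Reagents that add atoms: benzyl bromide, BrCc1ccccc1
Why: Williamson benzylation that should stop after two groups, because the last hydroxyl is hydrogen-bonded to the ketone and is much less nucleophilic.

Step 10
Reactants: 16 methyl 4-[2,6-bis(benzyloxy)-4-(methoxymethoxy)phenoxy]benzoate; 18 1-[2,4-bis(benzyloxy)-6-hydroxyphenyl]ethan-1-one
Product: 19 1-[2,4-bis(benzyloxy)-6-hydroxyphenyl]-3-{4-[2,6-bis(benzyloxy)-4-(methoxymethoxy)phenoxy]phenyl}propane-1,3-dione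
Conditions: 18 (1.3 equiv), LiN(SiMe3)2 (4 equiv), THF, −78 °C → rt; aq. NH4Cl
Reagents that add atoms: none
Why: crossed Claisen condensation of the dilithium phenoxide–enolate of 18 with the non-enolisable methyl ester 16, driven forward by formation of the stable diketonate.

Step 11
Reactants: 19 1-[2,4-bis(benzyloxy)-6-hydroxyphenyl]-3-{4-[2,6-bis(benzyloxy)-4-(methoxymethoxy)phenoxy]phenyl}propane-1,3-dione
Product: 21 5,7-bis(benzyloxy)-2-{4-[2,6-bis(benzyloxy)-4-hydroxyphenoxy]phenyl}-4H-chromen-4-one, via MOM-protected flavone 20 (not isolated)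
Conditions: conc. HCl (5 equiv), MeOH/THF, 55 °C
Reagents that add atoms: none
Why: acid-catalysed cyclodehydration closes the pyranone of unit 2 (phenol onto the enolised diketone, loss of water), and the same methanolic acid then cleaves the MOM acetal, conditions under which aryl benzyl ethers should persist.

Step 12
Reactants: 21 5,7-bis(benzyloxy)-2-{4-[2,6-bis(benzyloxy)-4-hydroxyphenoxy]phenyl}-4H-chromen-4-one
Product: 22 5,7-bis(benzyloxy)-2-{4-[2,6-bis(benzyloxy)-4-hydroxy-3-iodophenoxy]phenyl}-4H-chromen-4-one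
Conditions: NIS (1.0 equiv), CH2Cl2/MeCN, −20 °C → 0 °C
Reagents that add atoms: N-iodosuccinimide, O=C1CCC(=O)N1I
Why: electrophilic aromatic iodination of the most electron-rich ring at a position ortho to the free phenol, where the two ortho carbons are equivalent so only one regioisomer can form, and where one equivalent at low temperature should limit a second iodination.

Step 13
Reactants: 22 5,7-bis(benzyloxy)-2-{4-[2,6-bis(benzyloxy)-4-hydroxy-3-iodophenoxy]phenyl}-4H-chromen-4-one; 23 4-ethynylanisole
Product: 25 5,7-bis(benzyloxy)-6-{4-[5,7-bis(benzyloxy)-4-oxo-4H-chromen-2-yl]phenoxy}-2-(4-methoxyphenyl)-4H-chromen-4-one, via aryl alkynyl ketone 24 (not isolated)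
Conditions: PdCl2(PPh3)2 (5 mol %), CO (5 bar), Et2NH, DMF, 80 °C
Reagents that add atoms: carbon monoxide, [C-]#[O+]
Why: carbonylative Sonogashira-type coupling (oxidative addition, CO insertion, alkynylation) gives the o-hydroxyaryl ynone, which under the secondary amine should close 6-endo through the amine adduct to the flavone of unit 1 and not 5-exo to an aurone.

Step 14
Reactants: 25 5,7-bis(benzyloxy)-6-{4-[5,7-bis(benzyloxy)-4-oxo-4H-chromen-2-yl]phenoxy}-2-(4-methoxyphenyl)-4H-chromen-4-one
Product: 26 cryptomerin A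
Conditions: H2 (1 atm), 10% Pd/C, THF/MeOH, rt
Reagents that add atoms: none
Why: catalytic hydrogenolysis of the four aryl benzyl ethers, which at ambient pressure and temperature should leave the methyl ether, the diaryl ether and the conjugated C2=C3 bonds of both flavones intact.

**Compound list**

1 | 3,4,5-trihydroxybenzaldehyde | O=Cc1cc(O)c(O)c(O)c1 | starting material
2 | 4-(allyloxy)-3,5-dihydroxybenzaldehyde | O=Cc1cc(O)c(OCC=C)c(O)c1 | intermediate
3 | 4-(allyloxy)-3,5-bis(benzyloxy)benzaldehyde | O=Cc1cc(OCc2ccccc2)c(OCC=C)c(OCc2ccccc2)c1 | intermediate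
4 | 4-(allyloxy)-3,5-bis(benzyloxy)phenyl formate (not isolated) | O=COc1cc(OCc2ccccc2)c(OCC=C)c(OCc2ccccc2)c1 | intermediate
5 | 4-(allyloxy)-3,5-bis(benzyloxy)phenol | Oc1cc(OCc2ccccc2)c(OCC=C)c(OCc2ccccc2)c1 | intermediate
6 | 2-(allyloxy)-1,3-bis(benzyloxy)-5-(methoxymethoxy)benzene | COCOc1cc(OCc2ccccc2)c(OCC=C)c(OCc2ccccc2)c1 | intermediate
7 | 2,6-bis(benzyloxy)-4-(methoxymethoxy)phenol | COCOc1cc(OCc2ccccc2)c(O)c(OCc2ccccc2)c1 | intermediate
8 | trichloroethylene | ClC=C(Cl)Cl | starting material
9 | dichloroacetylene (not isolated) | ClC#CCl | intermediate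
10 | 1,3-bis(benzyloxy)-2-{[(E)-1,2-dichloroethenyl]oxy}-5-(methoxymethoxy)benzene | Cl/C=C(/Cl)Oc1c(OCc2ccccc2)cc(OCOC)cc1OCc1ccccc1 | intermediate
11 | 1,3-bis(benzyloxy)-2-[(chloroethynyl)oxy]-5-(methoxymethoxy)benzene (not isolated) | ClC#COc1c(OCc2ccccc2)cc(OCOC)cc1OCc1ccccc1 | intermediate
12 | lithium 2-[2,6-bis(benzyloxy)-4-(methoxymethoxy)phenoxy]ethynide (not isolated) | [Li]C#COc1c(OCc2ccccc2)cc(OCOC)cc1OCc1ccccc1 | intermediate
13 | 1,3-bis(benzyloxy)-2-(ethynyloxy)-5-(methoxymethoxy)benzene | C#COc1c(OCc2ccccc2)cc(OCOC)cc1OCc1ccccc1 | intermediate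
14 | methyl coumalate (methyl 2-oxo-2H-pyran-5-carboxylate) | COC(=O)c1ccc(=O)oc1 | starting material
15 | methyl 8-[2,6-bis(benzyloxy)-4-(methoxymethoxy)phenoxy]-3-oxo-2-oxabicyclo[2.2.2]octa-5,7-diene-6-carboxylate (racemic, one enantiomer drawn; not isolated) | COC(=O)C1=C[C@H]2C(=O)O[C@@H]1C=C2Oc1c(OCc2ccccc2)cc(OCOC)cc1OCc1ccccc1 | intermediate
16 | methyl 4-[2,6-bis(benzyloxy)-4-(methoxymethoxy)phenoxy]benzoate | COC(=O)c1ccc(Oc2c(OCc3ccccc3)cc(OCOC)cc2OCc2ccccc2)cc1 | intermediate
17 | 2',4',6'-trihydroxyacetophenone | CC(=O)c1c(O)cc(O)cc1O | starting material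
18 | 1-[2,4-bis(benzyloxy)-6-hydroxyphenyl]ethan-1-one | CC(=O)c1c(O)cc(OCc2ccccc2)cc1OCc1ccccc1 | intermediate
19 | 1-[2,4-bis(benzyloxy)-6-hydroxyphenyl]-3-{4-[2,6-bis(benzyloxy)-4-(methoxymethoxy)phenoxy]phenyl}propane-1,3-dione | O=C(CC(=O)c1ccc(Oc2c(OCc3ccccc3)cc(OCOC)cc2OCc2ccccc2)cc1)c1c(O)cc(OCc2ccccc2)cc1OCc1ccccc1 | intermediate
20 | 5,7-bis(benzyloxy)-2-{4-[2,6-bis(benzyloxy)-4-(methoxymethoxy)phenoxy]phenyl}-4H-chromen-4-one (not isolated) | COCOc1cc(OCc2ccccc2)c(Oc2ccc(-c3cc(=O)c4c(OCc5ccccc5)cc(OCc5ccccc5)cc4o3)cc2)c(OCc2ccccc2)c1 | intermediate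
21 | 5,7-bis(benzyloxy)-2-{4-[2,6-bis(benzyloxy)-4-hydroxyphenoxy]phenyl}-4H-chromen-4-one | Oc1cc(OCc2ccccc2)c(Oc2ccc(-c3cc(=O)c4c(OCc5ccccc5)cc(OCc5ccccc5)cc4o3)cc2)c(OCc2ccccc2)c1 | intermediate
22 | 5,7-bis(benzyloxy)-2-{4-[2,6-bis(benzyloxy)-4-hydroxy-3-iodophenoxy]phenyl}-4H-chromen-4-one | Oc1cc(OCc2ccccc2)c(Oc2ccc(-c3cc(=O)c4c(OCc5ccccc5)cc(OCc5ccccc5)cc4o3)cc2)c(OCc2ccccc2)c1I | intermediate
23 | 4-ethynylanisole (1-ethynyl-4-methoxybenzene) | C#Cc1ccc(OC)cc1 | starting material
24 | 5,7-bis(benzyloxy)-2-[4-({2,6-bis(benzyloxy)-4-hydroxy-3-[3-(4-methoxyphenyl)prop-2-ynoyl]phenyl}oxy)phenyl]-4H-chromen-4-one (not isolated) | COc1ccc(C#CC(=O)c2c(O)cc(OCc3ccccc3)c(Oc3ccc(-c4cc(=O)c5c(OCc6ccccc6)cc(OCc6ccccc6)cc5o4)cc3)c2OCc2ccccc2)cc1 | intermediate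
25 | 5,7-bis(benzyloxy)-6-{4-[5,7-bis(benzyloxy)-4-oxo-4H-chromen-2-yl]phenoxy}-2-(4-methoxyphenyl)-4H-chromen-4-one (tetra-O-benzylcryptomerin A) | COc1ccc(-c2cc(=O)c3c(OCc4ccccc4)c(Oc4ccc(-c5cc(=O)c6c(OCc7ccccc7)cc(OCc7ccccc7)cc6o5)cc4)c(OCc4ccccc4)cc3o2)cc1 | intermediate
26 | cryptomerin A, 5,7-dihydroxy-6-[4-(5,7-dihydroxy-4-oxo-4H-chromen-2-yl)phenoxy]-2-(4-methoxyphenyl)-4H-chromen-4-one | COc1ccc(-c2cc(=O)c3c(O)c(Oc4ccc(-c5cc(=O)c6c(O)cc(O)cc6o5)cc4)c(O)cc3o2)cc1 | target

**Step count.** Total: 14 steps. Longest linear sequence: 13 steps (steps 1–8, then 10–14); step 9 is a one-step side branch.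

**Steps most likely to fail**

Step 8. The ynol ether may oligomerise or be hydrated to the aryl acetate faster than it adds to the pyrone, or the coumalate may be used up by self-dimerisation before the cycloaddition is complete. The fallback makes the ether bond directly: phenol 7 is coupled with methyl 4-iodobenzoate under Ullmann-type conditions (CuI, picolinic acid, K3PO4, DMSO, 90 °C), which are known to accept phenols with two ortho substituents. It sets out from 7, bypasses steps 6–8 and rejoins the route at 16; no new compound is made (F0).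

Step 13. CO insertion may lose to direct alkynylation of the hindered, electron-rich aryl–palladium species (leading on to a benzofuran), the ynone may close 5-exo to the aurone, or the iodide may simply be reduced. The fallback sets out from 22 and installs the ketone stepwise. Stille coupling with tributyl(1-ethoxyvinyl)stannane (PdCl2(PPh3)2, toluene, 100 °C) should give the 1-ethoxyvinyl arene F1, and dilute HCl in THF hydrolyses it to the o-hydroxyacetophenone F2. C-Aroylation of its dilithium enolate (LiN(SiMe3)2, THF, −78 °C, then 4-methoxybenzoyl chloride) gives the 1,3-diketone F3, and cyclodehydration (TsOH, toluene, 80 °C) rejoins the route at 25.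

Step 7. The terminal ynol ether may be lost by oligomerisation or hydration during the protic quench, the aqueous work-up and concentration. The fallback sets out from 10 and captures the acetylide instead of protonating it: the same lithiation is quenched with Me3SiCl to give the C-trimethylsilyl ynol ether F4, which should tolerate chromatography and storage. Bu4NF in THF at −20 °C then releases 13 in solution directly before the cycloaddition, so the route is rejoined at 13.

**Further compounds**

F0 | step 8 | none | none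
F1 | step 13 | 5,7-bis(benzyloxy)-2-{4-[2,6-bis(benzyloxy)-3-(1-ethoxyethenyl)-4-hydroxyphenoxy]phenyl}-4H-chromen-4-one | CCOC(=C)c1c(O)cc(OCc2ccccc2)c(Oc2ccc(-c3cc(=O)c4c(OCc5ccccc5)cc(OCc5ccccc5)cc4o3)cc2)c1OCc1ccccc1
F2 | step 13 | 2-{4-[3-acetyl-2,6-bis(benzyloxy)-4-hydroxyphenoxy]phenyl}-5,7-bis(benzyloxy)-4H-chromen-4-one | CC(=O)c1c(O)cc(OCc2ccccc2)c(Oc2ccc(-c3cc(=O)c4c(OCc5ccccc5)cc(OCc5ccccc5)cc4o3)cc2)c1OCc1ccccc1
F3 | step 13 | 1-{2,4-bis(benzyloxy)-3-[4-(5,7-bis(benzyloxy)-4-oxo-4H-chromen-2-yl)phenoxy]-6-hydroxyphenyl}-3-(4-methoxyphenyl)propane-1,3-dione | COc1ccc(C(=O)CC(=O)c2c(O)cc(OCc3ccccc3)c(Oc3ccc(-c4cc(=O)c5c(OCc6ccccc6)cc(OCc6ccccc6)cc5o4)cc3)c2OCc2ccccc2)cc1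
F4 | step 7 | {[2,6-bis(benzyloxy)-4-(methoxymethoxy)phenoxy]ethynyl}trimethylsilane | C[Si](C)(C)C#COc1c(OCc2ccccc2)cc(OCOC)cc1OCc1ccccc1
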